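The numbers of this flask are made up; no experiment stands behind them.

The easy step comes first: the gas dissolves at a rate that can be reckoned on one line.

| flask | starting material | second substrate | gas | temperature | time | remark |
|---|---|---|---|---|---|---|
| epsilon | 0.20 mM | 0.400 mM | 0.015 mM (held) | 60 °C | 40 s |  |
| delta | 0.20 mM | 0.400 mM | 0.015 mM (held) | 10 °C | 40 s |  |
| eta | 0.20 mM | 0.400 mM | 0.015 mM (held) |  | 40 s | at 60 °C until 12 s, from then on at 10 °C |
| zeta | 0.20 mM | 0.400 mM | 0.015 mM (held) | 35 °C | 40 s |  |

    gas ⇌ coupling partner, rate k1*(csat - [coupling partner]) (k1 = 0.79 s⁻¹, csat = 0.015 mM)
    starting material + coupling partner → target (k2 = 15000 L mol⁻¹ s⁻¹, Ea2 = 43.0 kJ mol⁻¹)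
    starting material + target → side product (k3 = 44 L mol⁻¹ s⁻¹, Ea3 = 39.0 kJ mol⁻¹)
    starting material + second substrate → cross product (k4 = 470 L mol⁻¹ s⁻¹, Ea4 = 45.0 kJ mol⁻¹)
    second substrate + coupling partner → second product (k5 = 58000 L mol⁻¹ s⁻¹, Ea5 = 11.0 kJ mol⁻¹)
    second substrate ⇌ dormant form (K6 = 0.18, k6 = 0.21 s⁻¹, Ea6 = 84.0 kJ mol⁻¹, ΔH6 = −24.0 kJ mol⁻¹)
    (constants at 60 °C)

* which flask leads in amount of target, in percent of the starting material charged ("all alike" within 1.5 percentage points) (epsilon / delta / eta / zeta / all alike)
* how much target is there at the end, in percent of the starting material charged: epsilon
* how much target is there at the end, in percent of the starting material charged: delta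
* how much target is there at the end, in percent of the starting material charged: eta
* how much target is there at the end, in percent of the starting material charged: zeta

- percent here means starting material units held: one side product counts as two
- at the start none of coupling partner is dissolved
- constants are those at 60 °C; use the activation energies and enthalpies for any other temperature

This reckoning is done by hand. At the first instant no coupling partner is dissolved, so the feed F, the transfer coefficient times the saturation concentration, stands at its full 0.0118 mM s⁻¹. Dividing the charge of second substrate by F gives 33.8 s. This is the clearing time τ, the time the full feed needs to pay for that charge. The dissolving step is given no activation energy, and the charges match, so this τ is the same for the recipes.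

Each dissolved unit then meets a race. At the constants of 60 °C, second substrate takes coupling partner with a pseudo-first-order constant of 23.2 s⁻¹. Starting material takes it with 3.00 s⁻¹, so target loses the race 7.73 to one at the start. This estimate therefore puts coupling partner near 4.52 × 10⁻⁴ mM at the start at 60 °C, far below saturation, and at that stage dissolving is the rate-limiting step.

Meanwhile cross product forms. At 60 °C its step gives starting material a half-life of 3.69 s at the start, much shorter than the wait. Cooling slows this step through its 45.0 kJ mol⁻¹.

In the middle, cross product formation spends second substrate without using the feed, and a whole charge of starting material spent this way takes 16.9 s off τ. The dormant form holds some second substrate back; in zeta the pair relaxes by that step, both ways together, with a half-life of 10.3 s.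

Once that charge is paid for, coupling partner climbs toward saturation. At saturation, starting material goes to target with a pseudo-first-order constant of 0.225 s⁻¹ at 60 °C, and this falls on cooling through 43.0 kJ mol⁻¹. The window after τ lasts 6.24 s. At the full feed that window is worth 37.0% of the starting material charge, but the feed falls as coupling partner climbs. The hand reckoning stops at this window figure and gives no answer for each flask.

The forecast names zeta. It gives epsilon 24%, delta 13.5%, eta 13% and zeta 33%, with a range for zeta from 27% to 39%. Its ground is that “the second substrate scavenges the coupling partner until it is used up”.

The simulation puts zeta first, with epsilon 23.4%, delta 9.38%, eta 12.0% and zeta 27.2%. The forecast's leader stands, and its zeta figure lies above the result, though inside its range. In zeta, cross product formation uses starting material 1.8 times as fast as target formation at 16.2 s, but 0.0091 times as fast at 40.0 s. By then, past τ of 33.8 s, 0.77% of the second substrate remains unbound in zeta.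

One neighbour flask is zeta with 1.6 mM of second substrate, so its clearing time is 135 s, far beyond the reading at 40 s. By this reckoning no window opens in that neighbour before the reading, so its target is expected below the 27.2% of zeta. The simulation gives that neighbour 0.564% target and 98.7% cross product, with 42% of the second substrate left unbound.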